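Both acetate oxygens are traced back to a single O2 molecule. In the butenolide ring the exocyclic carbons C13 (on C11) and C8 (on C7) stand on the same side of the fully substituted C7=C11 double bond. This is where the ends of a diene C13=C11–C7=C8 arrive after a [4+2] addition. One photooxygenation therefore makes both C–O bonds, moves the alkene into the butenolide and creates C8. Its substrate is a ten-membered α-methylene-β-alkylidene lactone whose five-membered ring holds the diene s-cis. Both epoxides, the Z-C1=C10 alkene and the C9 glycidate are already present. The Z-C7=C8 bond stems from a stereodefined 2-iodo-1,3-diene, and the lactone is oxidised into place directly before the key step.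

Key step: step 26

Numbering used in all names: ring carbons are C1 (alkene CH), C2/C3 (epoxide), C4 (bears the methyl C15)/C5 (epoxide), C6 (lactone O–CH), C7, C8, C9 and C10 (bears C14). C11, C12 and C13 are the α-carbon, carbonyl carbon and exocyclic carbon of the lactone.

Remark on C6: carbon nucleophiles add to a cis-2,3-epoxy aldehyde to give the erythro epoxy alcohol, whereas C5/C6 of the target are threo. C6 is therefore made by addition and then inverted on an open-chain compound (steps 17 and 19). The ring is closed at C9–C10, where C6 controls the new centre.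

Remark on the diene: H7 of an α-methylene lactone is only allylic, because it is cross-conjugated with C12=O. The diene is therefore not made by elimination, and C7=C8 is brought in with fixed geometry.

Remark on labels: CIP labels at C2, C4, C5 and C9 change in some intermediates only because substituent priorities change. The spatial arrangement stays that of the target.

**Fragment A (C1–C6, C10, C14, C15)**

Step 1
Reactants: 1 but-2-yn-1-ol
Product: 3 (2Z)-3-iodobut-2-en-1-ol, via cyclic alkenylaluminate 2 (not isolated)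
Conditions: NaAlH2(OCH2CH2OMe)2, THF, 0 °C to rt; then N-iodosuccinimide, −78 °C
Reagents that add atoms: N-iodosuccinimide, O=C1CCC(=O)N1I
Why: Hydroxyl-directed trans-hydroalumination of a propargylic alcohol puts aluminium on the distal alkyne carbon, and iodinolysis with retention gives the Z-iodide only, which later makes C3 and C6 cis on the C4–C5 epoxide.

Step 2
Reactants: 3 (2Z)-3-iodobut-2-en-1-ol; 4 ethyl acrylate
Product: 5 ethyl (2E,4Z)-6-hydroxy-4-methylhexa-2,4-dienoate
Conditions: Pd(OAc)2 (5 mol %), Ag2CO3, MeCN, 50 °C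
Reagents that add atoms: none
Why: Mizoroki–Heck alkenylation of an acrylate keeps the geometry of the alkenyl iodide and forms the new C2=C3 bond E, the silver salt scavenging iodide so that Z/E scrambling is suppressed.

Step 3
Reactants: 5 ethyl (2E,4Z)-6-hydroxy-4-methylhexa-2,4-dienoate
Product: 6 ethyl (2E)-3-[(2R,3S)-3-(hydroxymethyl)-2-methyloxiran-2-yl]prop-2-enoate
Conditions: Ti(OiPr)4 (20 mol %), L-(+)-diethyl tartrate (24 mol %), t-BuOOH, 4 Å MS, CH2Cl2, −20 °C
Reagents that add atoms: tert-butyl hydroperoxide, CC(C)(C)OO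
Why: Katsuki–Sharpless asymmetric epoxidation acts only on the alkene that bears the allylic hydroxyl (the enoate alkene is electron-poor and undirected), and with the L-(+)-tartrate a Z-3,3-disubstituted allylic alcohol of the nerol type is oxidised on the face that gives the C4/C5 arrangement of the target.

Step 4
Reactants: 6 ethyl (2E)-3-[(2R,3S)-3-(hydroxymethyl)-2-methyloxiran-2-yl]prop-2-enoate
Product: 7 ethyl (2E)-3-[(2R,3S)-2-methyl-3-(triethylsilyloxymethyl)oxiran-2-yl]prop-2-enoate
Conditions: Et3SiCl, imidazole, CH2Cl2, 0 °C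
Reagents that add atoms: chlorotriethylsilane, CC[Si](Cl)(CC)CC
Why: Routine silylation of a primary alcohol; the triethylsilyl ether withstands the hydride, titanium and ylide steps and can later be oxidised without prior cleavage.

Step 5
Reactants: 7 ethyl (2E)-3-[(2R,3S)-2-methyl-3-(triethylsilyloxymethyl)oxiran-2-yl]prop-2-enoate
Product: 8 (2E)-3-[(2R,3S)-2-methyl-3-(triethylsilyloxymethyl)oxiran-2-yl]prop-2-en-1-ol
Conditions: i-Bu2AlH (2.2 equiv), CH2Cl2, −78 °C; aq. potassium sodium tartrate
Reagents that add atoms: none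
Why: 1,2-Reduction of an enoate by i-Bu2AlH at low temperature, which leaves the trisubstituted epoxide and the silyl ether alone.

Step 6
Reactants: 8 (2E)-3-[(2R,3S)-2-methyl-3-(triethylsilyloxymethyl)oxiran-2-yl]prop-2-en-1-ol
Product: 9 [(2R,3S)-3-[(2S,3S)-2-methyl-3-(triethylsilyloxymethyl)oxiran-2-yl]oxiran-2-yl]methanol (C2 R, C3 S, C4 S, C5 S)
Conditions: Ti(OiPr)4 (10 mol %), D-(−)-diethyl tartrate (12 mol %), t-BuOOH, 4 Å MS, CH2Cl2, −20 °C
Reagents that add atoms: tert-butyl hydroperoxide, CC(C)(C)OO
Why: Second Katsuki–Sharpless epoxidation, now of an E-disubstituted allylic alcohol, the most reliable substrate class, so that the D-(−)-tartrate and not the neighbouring epoxide decides the face and sets C2 and C3 as a trans epoxide.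

Step 7
Reactants: 9 bis-epoxy alcohol
Product: 10 (2S,3S)-3-[(2S,3S)-2-methyl-3-(triethylsilyloxymethyl)oxiran-2-yl]oxirane-2-carbaldehyde (C1 aldehyde)
Conditions: TEMPO (10 mol %), PhI(OAc)2, CH2Cl2, rt
Reagents that add atoms: none
Why: Oxoammonium (TEMPO) oxidation stops cleanly at the aldehyde under almost neutral conditions that epoxides and silyl ethers tolerate.

Step 8
Reactants: 10 bis-epoxy aldehyde
Product: 11 ethyl (2Z)-2-iodo-3-{(2R,3S)-3-[(2S,3S)-2-methyl-3-(triethylsilyloxymethyl)oxiran-2-yl]oxiran-2-yl}prop-2-enoate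
Conditions: Ph3P=CHCO2Et, N-iodosuccinimide, CH2Cl2, −20 °C; then 10, −20 °C to rt
Reagents that add atoms: ethyl (triphenylphosphoranylidene)acetate, CCOC(=O)C=P(c1ccccc1)(c1ccccc1)c1ccccc1; N-iodosuccinimide, O=C1CCC(=O)N1I
Why: Wittig olefination with the stabilised α-iodo ylide, formed in the flask by iodination of the parent ylide, puts the ester trans to C2 and so gives the Z-iodoenoate in which iodine holds the place of C9.

Step 9
Reactants: 11 Z-iodoenoate
Product: 12 (2Z)-2-iodo-3-{(2R,3S)-3-[(2S,3S)-2-methyl-3-(triethylsilyloxymethyl)oxiran-2-yl]oxiran-2-yl}prop-2-en-1-ol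
Conditions: i-Bu2AlH (2.2 equiv), CH2Cl2, −78 °C; aq. potassium sodium tartrate
Reagents that add atoms: none
Why: 1,2-Reduction of the ester with i-Bu2AlH at −78 °C, which does not touch alkenyl iodides, epoxides or silyl ethers.

Step 10
Reactants: 12 iodo allylic alcohol
Product: 13 14-O-tert-butyldiphenylsilyl ether of 12
Conditions: t-BuPh2SiCl, imidazole, CH2Cl2, 0 °C to rt
Reagents that add atoms: tert-butylchlorodiphenylsilane, CC(C)(C)[Si](Cl)(c1ccccc1)c1ccccc1
Why: Routine silylation; the bulky, acid-stable tert-butyldiphenylsilyl group outlasts the later removal of triethylsilyl and tert-butyldimethylsilyl groups and shields the C14 hydrogens in the key step.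

Step 11
Reactants: 13 bis-silyl ether
Product: 14 (2R,3R)-3-{(2S,3R)-3-[(1Z)-3-(tert-butyldiphenylsilyloxy)-2-iodoprop-1-enyl]oxiran-2-yl}-3-methyloxirane-2-carbaldehyde (C6 aldehyde)
Conditions: (COCl)2, DMSO, CH2Cl2, −78 to −40 °C; then Et3N, −78 to −20 °C
Reagents that add atoms: none
Why: Swern oxidation of a primary triethylsilyl ether: the chlorosulfonium salt cleaves the O–Si bond and the alkoxysulfonium ion collapses to the aldehyde, whereas the hindered silyl ether is inert and H5 on the epoxide is not epimerisable.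

**Fragment B (C7–C9, C11–C13)**

Step 12
Reactants: 15 2-bromoprop-2-en-1-ol
Product: 16 (2-bromoprop-2-enyloxy)(tert-butyl)dimethylsilane
Conditions: t-BuMe2SiCl, imidazole, CH2Cl2, 0 °C to rt
Reagents that add atoms: tert-butylchlorodimethylsilane, CC(C)(C)[Si](C)(C)Cl
Why: Routine silylation that distinguishes O12 from the hydroxyl (O9) needed to direct step 14.

Step 13
Reactants: 16 silylated bromoallyl alcohol; 17 prop-2-yn-1-ol
Product: 18 5-(tert-butyldimethylsilyloxy)-4-methylidenepent-2-yn-1-ol
Conditions: PdCl2(PPh3)2 (3 mol %), CuI (6 mol %), i-Pr2NH, THF, rt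
Reagents that add atoms: none
Why: Sonogashira coupling of an alkenyl bromide with a terminal alkyne joins C7 to C11 and tolerates the free hydroxyl.

Step 14
Reactants: 18 enynol
Product: 20 (2Z)-5-(tert-butyldimethylsilyloxy)-3-iodo-4-methylidenepent-2-en-1-ol, via cyclic alkenylaluminate 19 (not isolated)
Conditions: NaAlH2(OCH2CH2OMe)2, THF, 0 °C; then N-iodosuccinimide, −78 °C
Reagents that add atoms: N-iodosuccinimide, O=C1CCC(=O)N1I
Why: Same hydroxyl-directed trans-hydroalumination–iodination as in step 1: hydride goes to C8, aluminium then iodine to C7 cis to C9, which fixes the Z-C7=C8 geometry of the later diene.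

**Fragment C (glycidic acid)**

Step 15
Reactants: 21 2-methylprop-2-en-1-ol
Product: 22 [(2R)-2-methyloxiran-2-yl]methanol
Conditions: Ti(OiPr)4 (5 mol %), D-(−)-diisopropyl tartrate (7 mol %), t-BuOOH, 4 Å MS, CH2Cl2, −20 °C
Reagents that add atoms: tert-butyl hydroperoxide, CC(C)(C)OO
Why: Katsuki–Sharpless asymmetric epoxidation of a 2-substituted allylic alcohol; the D-(−)-tartrate gives the R-epoxy alcohol, which sets the only stereocentre of the glycidate.

Step 16
Reactants: 22 [(2R)-2-methyloxiran-2-yl]methanol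
Product: 23 (2S)-2-methyloxirane-2-carboxylic acid
Conditions: TEMPO (10 mol %), PhI(OAc)2 (2.2 equiv), MeCN–H2O, 0 °C to rt
Reagents that add atoms: water, O
Why: TEMPO-catalysed oxidation in the presence of water carries the primary alcohol through the aldehyde hydrate to the acid without touching the quaternary stereocentre (the label changes from R to S by priority only).

**Assembly**

Step 17
Reactants: 20 iodo dienol; 14 C6 aldehyde
Product: 25 (6S)-diol, open-chain C6–C7 coupled compound (14-OTBDPS, 10-iodo, 1(10)Z, 2,3- and 4,5-epoxides, 6-OH, 7(8)Z, 9-OH, 11(13)-ene, 12-OTBS; 2R,3S,4S,5S,6S), via dilithio species 24 (not isolated)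
Conditions: 20, t-BuLi (3.1 equiv), Et2O, −78 °C; then 14, −78 °C; H2O
Reagents that add atoms: none
Why: Iodine–lithium exchange with retention gives the alkoxide-stabilised alkenyllithium, whose 1,2-addition to the aldehyde outruns exchange with the second iodide; a cis-epoxy aldehyde reacts through the conformer with the formyl hydrogen over the ring and is attacked past the epoxide oxygen, away from the cis C3 substituent, so the 5,6-erythro (6S) alcohol should dominate.

Step 18
Reactants: 25 (6S)-diol
Product: 26 9-O-triethylsilyl ether of 25 (6-OH free)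
Conditions: Et3SiCl (1.05 equiv), imidazole, CH2Cl2, −40 °C
Reagents that add atoms: chlorotriethylsilane, CC[Si](Cl)(CC)CC
Why: Selective silylation of the primary allylic hydroxyl at low temperature; the flanked secondary C6 hydroxyl reacts much more slowly.

Step 19
Reactants: 26 (6S)-alcohol
Product: 27 (6R)-picolinate (6-O-pyridine-2-carbonyl, C6 inverted; 2R,3S,4S,5S,6R)
Conditions: pyridine-2-carboxylic acid, PPh3, diisopropyl azodicarboxylate, THF, −20 °C to rt
Reagents that add atoms: pyridine-2-carboxylic acid, OC(=O)c1ccccn1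
Why: Mitsunobu esterification (SN2 on the oxyphosphonium salt) inverts C6 to the required 5,6-threo 6R configuration, the textbook correction of erythro epoxy alcohols, and the picolinate serves as a protecting group that can later be removed without base.

Step 20
Reactants: 27 (6R)-picolinate
Product: 28 Z-enal (C9 aldehyde, otherwise as 27)
Conditions: (COCl)2, DMSO, CH2Cl2, −78 to −40 °C; then Et3N, −78 to −30 °C
Reagents that add atoms: none
Why: Swern oxidation of the primary allylic triethylsilyl ether as in step 11; the tert-butyl-substituted silyl ethers stay on and the short, cold exposure to Et3N keeps the Z-enal intact.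

Step 21
Reactants: 28 iodo Z-enal
Product: 29 macrocyclic alcohol (cyclodeca-1(10),7-diene; 6-O-picolinate, 9-OH, C7 bearing 3-(TBSO)prop-1-en-2-yl, 14-OTBDPS; 2R,3S,4S,5S,6R,9S)
Conditions: CrCl2 (10 equiv), NiCl2 (1 mol % of the CrCl2), DMSO–THF, rt, slow addition to 1 mM
Reagents that add atoms: none
Why: Nozaki–Hiyama–Kishi reaction: NiCl2-catalysed formation of the alkenylchromium species from the Z-iodide with retention and its chemoselective 1,2-addition to the aldehyde close the ten-membered ring at high dilution; allylic 1,3-strain keeps H6 in the plane of the s-trans Z-enal, the short C5–C1 tether leaves C6 on one face only, and attack of C10 on that face gives the C9 arrangement of the target.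

Step 22
Reactants: 29 macrocyclic alcohol; 23 (2S)-2-methyloxirane-2-carboxylic acid
Product: 31 9-O-[(2S)-2-methyloxirane-2-carbonyl] ester of 29, via mixed anhydride 30 (not isolated)
Conditions: 23, 2,4,6-trichlorobenzoyl chloride, Et3N, toluene, rt; then 29, DMAP, 0 °C to rt
Reagents that add atoms: none
Why: Yamaguchi esterification through the mixed anhydride acylates hindered secondary alcohols with retention at C9, and the acid has no α-hydrogen to epimerise.

Step 23
Reactants: 31 glycidate picolinate
Product: 32 6-alcohol (picolinate removed)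
Conditions: Cu(OAc)2 (30 mol %), MeOH–CH2Cl2, rt
Reagents that add atoms: none
Why: Chelation-assisted transesterification: Cu(OAc)2 binds the pyridine nitrogen and the ester carbonyl, so methanol cleaves only the picolinate under neutral conditions and the glycidate, epoxides and silyl ethers remain.

Step 24
Reactants: 32 6-alcohol
Product: 33 6,12-diol
Conditions: HF·pyridine, pyridine, THF, 0 °C
Reagents that add atoms: none
Why: Fluoride-mediated desilylation; buffered HF·pyridine removes a primary tert-butyldimethylsilyl ether far faster than a tert-butyldiphenylsilyl ether and is mild enough for epoxides.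

Step 25
Reactants: 33 6,12-diol
Product: 35 dienyl lactone (12,6-olide with the C13=C11–C7=C8 diene, 7(8)Z, 9-O-glycidate, 14-OTBDPS; 2R,3S,4S,5S,6R,9S,2′S), via lactol 34 (not isolated)
Conditions: TEMPO (20 mol %), PhI(OAc)2 (2.5 equiv), CH2Cl2, rt; used at once
Reagents that add atoms: none
Why: TEMPO oxidation picks the primary allylic alcohol, the enal is trapped by the C6 hydroxyl as a five-membered lactol and this is oxidised on to the lactone (oxidative lactonisation of a 1,4-diol), which unveils the reactive diene only now.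

Step 26
Reactants: 35 dienyl lactone
Product: 36 8,13-endoperoxide (3,6-dihydro-1,2-dioxine fused to the C7=C11 butenolide; 8R,9R)
Conditions: O2 (1 atm), tetraphenylporphyrin (1 mol %), CH2Cl2, −20 °C, visible-light LED
Reagents that add atoms: dioxygen, O=O
Why: Sensitised singlet oxygen adds in a concerted, suprafacial [4+2] manner to C13 and C8 of the diene, which the five-membered lactone holds s-cis with C9 in the outer position, so both C–O bonds form together and the π bond ends up as C7=C11. The closest known reaction type is the singlet-oxygen Diels–Alder reaction of 1,2-dialkylidenecycloalkanes and other s-cis dienes to 3,6-dihydro-1,2-dioxines. The only ring closed is the six-membered 1,2-dioxine, formed by cycloaddition of both termini at once and not by a stepwise exo or endo closure. C8 is the only new stereocentre: the chain C5–C4–C3–C2–C1–C10 leaves C6 anti to H6 and returns to C9 on the same side, so it covers that face and O2 must enter on the H6 face, which with the Z-C7=C8 geometry gives 8R. The step needs chemoselectivity over the ene reaction at C1=C10, which is secured because that alkene carries three allylic C–O bonds, its C2–H and C9–H bonds are poorly aligned, the bulky silyl ether shields the C14 hydrogens and the oxidisable senecioate is not yet present. Low temperature and the absence of base prevent Kornblum–DeLaMare cleavage through the vinylogously acidic H8.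

Step 27
Reactants: 36 endoperoxide
Product: 37 8,13-diol (butenolide)
Conditions: thiourea (1.1 equiv), MeOH–CH2Cl2, 0 °C
Reagents that add atoms: none
Why: Thiourea reduces the O–O bond of 3,6-dihydro-1,2-dioxines to the cis-ene-1,4-diol without base, so C8 keeps its configuration and H8 is not removed; one equivalent in the cold spares the epoxides.

Step 28
Reactants: 37 8,13-diol
Product: 38 8,13-diacetate
Conditions: Ac2O, pyridine, DMAP (5 mol %), CH2Cl2, 0 °C
Reagents that add atoms: acetic anhydride, CC(=O)OC(C)=O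
Why: Standard acetylation of the primary and the secondary hydroxyl, run at once so that lactone or glycidate migration to O8 cannot set in.

Step 29
Reactants: 38 8,13-diacetate
Product: 39 14-alcohol
Conditions: Bu4NF–AcOH (1:1), THF, 0 °C to rt
Reagents that add atoms: none
Why: Fluoride-mediated desilylation; buffering Bu4NF with AcOH keeps the medium near neutral so that acetates, glycidate, epoxides and the base-sensitive butenolide survive.

Step 30
Reactants: 39 14-alcohol; 40 3-methylbut-2-enoic acid
Product: 41 target CNP0279449.1 (2R,3S,4S,5S,6R,8R,9R,2′S; 1(10)Z)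
Conditions: N,N′-dicyclohexylcarbodiimide, DMAP (10 mol %), CH2Cl2, 0 °C
Reagents that add atoms: none
Why: Steglich esterification of the primary allylic alcohol; activating the acid with a carbodiimide avoids the vinylketene pathway of the acid chloride that would move the double bond out of conjugation.

**Compound list**

1 | but-2-yn-1-ol | CC#CCO | starting material
2 | cyclic alkenylaluminate from 1 (sodium salt) | CC1=CCO[Al-]1(OCCOC)OCCOC.[Na+] | intermediate
3 | (2Z)-3-iodobut-2-en-1-ol | OC/C=C(/C)I | intermediate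
4 | ethyl acrylate | C=CC(=O)OCC | starting material
5 | ethyl (2E,4Z)-6-hydroxy-4-methylhexa-2,4-dienoate | CCOC(=O)/C=C/C(C)=C\CO | intermediate
6 | ethyl (2E)-3-[(2R,3S)-3-(hydroxymethyl)-2-methyloxiran-2-yl]prop-2-enoate | CCOC(=O)/C=C/[C@@]1(C)O[C@H]1CO | intermediate
7 | triethylsilyl ether of 6 | CCOC(=O)/C=C/[C@@]1(C)O[C@H]1CO[Si](CC)(CC)CC | intermediate
8 | (2E)-3-[(2R,3S)-2-methyl-3-(triethylsilyloxymethyl)oxiran-2-yl]prop-2-en-1-ol | OC/C=C/[C@@]1(C)O[C@H]1CO[Si](CC)(CC)CC | intermediate
9 | bis-epoxy alcohol (2R,3S,4S,5S) | OC[C@H]1O[C@@H]1[C@@]1(C)O[C@H]1CO[Si](CC)(CC)CC | intermediate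
10 | bis-epoxy C1 aldehyde | O=C[C@H]1O[C@@H]1[C@@]1(C)O[C@H]1CO[Si](CC)(CC)CC | intermediate
11 | Z-α-iodoenoate | CCOC(=O)/C(I)=C/[C@H]1O[C@@H]1[C@@]1(C)O[C@H]1CO[Si](CC)(CC)CC | intermediate
12 | Z-2-iodo allylic alcohol | OC/C(I)=C/[C@H]1O[C@@H]1[C@@]1(C)O[C@H]1CO[Si](CC)(CC)CC | intermediate
13 | 14-OTBDPS, 6-OTES alkenyl iodide | CC(C)(C)[Si](OC/C(I)=C/[C@H]1O[C@@H]1[C@@]1(C)O[C@H]1CO[Si](CC)(CC)CC)(c1ccccc1)c1ccccc1 | intermediate
14 | C6 aldehyde | CC(C)(C)[Si](OC/C(I)=C/[C@H]1O[C@@H]1[C@@]1(C)O[C@H]1C=O)(c1ccccc1)c1ccccc1 | intermediate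
15 | 2-bromoprop-2-en-1-ol | OCC(Br)=C | starting material
16 | (2-bromoprop-2-enyloxy)(tert-butyl)dimethylsilane | C=C(Br)CO[Si](C)(C)C(C)(C)C | intermediate
17 | prop-2-yn-1-ol | C#CCO | starting material
18 | 5-(tert-butyldimethylsilyloxy)-4-methylidenepent-2-yn-1-ol | OCC#CC(=C)CO[Si](C)(C)C(C)(C)C | intermediate
19 | cyclic alkenylaluminate from 18 (sodium salt) | C=C(CO[Si](C)(C)C(C)(C)C)C1=CCO[Al-]1(OCCOC)OCCOC.[Na+] | intermediate
20 | (2Z)-5-(tert-butyldimethylsilyloxy)-3-iodo-4-methylidenepent-2-en-1-ol | OC/C=C(\I)C(=C)CO[Si](C)(C)C(C)(C)C | intermediate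
21 | 2-methylprop-2-en-1-ol | CC(=C)CO | starting material
22 | [(2R)-2-methyloxiran-2-yl]methanol | OC[C@]1(C)CO1 | intermediate
23 | (2S)-2-methyloxirane-2-carboxylic acid | OC(=O)[C@]1(C)CO1 | intermediate
24 | O,C7-dilithio derivative of 20 | [Li]OC/C=C(\[Li])C(=C)CO[Si](C)(C)C(C)(C)C | intermediate
25 | (6S)-diol | CC(C)(C)[Si](OC/C(I)=C/[C@H]1O[C@@H]1[C@@]1(C)O[C@H]1[C@@H](O)/C(=C\CO)C(=C)CO[Si](C)(C)C(C)(C)C)(c1ccccc1)c1ccccc1 | intermediate
26 | (6S)-alcohol, 9-OTES | CC(C)(C)[Si](OC/C(I)=C/[C@H]1O[C@@H]1[C@@]1(C)O[C@H]1[C@@H](O)/C(=C\CO[Si](CC)(CC)CC)C(=C)CO[Si](C)(C)C(C)(C)C)(c1ccccc1)c1ccccc1 | intermediate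
27 | (6R)-picolinate | CC(C)(C)[Si](OC/C(I)=C/[C@H]1O[C@@H]1[C@@]1(C)O[C@H]1[C@H](OC(=O)c1ccccn1)/C(=C\CO[Si](CC)(CC)CC)C(=C)CO[Si](C)(C)C(C)(C)C)(c1ccccc1)c1ccccc1 | intermediate
28 | iodo Z-enal | CC(C)(C)[Si](OC/C(I)=C/[C@H]1O[C@@H]1[C@@]1(C)O[C@H]1[C@H](OC(=O)c1ccccn1)/C(=C\C=O)C(=C)CO[Si](C)(C)C(C)(C)C)(c1ccccc1)c1ccccc1 | intermediate
29 | macrocyclic alcohol | C=C(CO[Si](C)(C)C(C)(C)C)/C1=C/[C@H](O)/C(CO[Si](c2ccccc2)(c2ccccc2)C(C)(C)C)=C\[C@H]2O[C@@H]2[C@@]2(C)O[C@H]2[C@@H]1OC(=O)c1ccccn1 | intermediate
30 | mixed anhydride of 23 and 2,4,6-trichlorobenzoic acid | O=C(OC(=O)[C@]1(C)CO1)c1c(Cl)cc(Cl)cc1Cl | intermediate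
31 | 9-O-glycidate, 6-O-picolinate | C=C(CO[Si](C)(C)C(C)(C)C)/C1=C/[C@H](OC(=O)[C@]2(C)CO2)/C(CO[Si](c2ccccc2)(c2ccccc2)C(C)(C)C)=C\[C@H]2O[C@@H]2[C@@]2(C)O[C@H]2[C@@H]1OC(=O)c1ccccn1 | intermediate
32 | 6-alcohol | C=C(CO[Si](C)(C)C(C)(C)C)/C1=C/[C@H](OC(=O)[C@]2(C)CO2)/C(CO[Si](c2ccccc2)(c2ccccc2)C(C)(C)C)=C\[C@H]2O[C@@H]2[C@@]2(C)O[C@H]2[C@@H]1O | intermediate
33 | 6,12-diol | C=C(CO)/C1=C/[C@H](OC(=O)[C@]2(C)CO2)/C(CO[Si](c2ccccc2)(c2ccccc2)C(C)(C)C)=C\[C@H]2O[C@@H]2[C@@]2(C)O[C@H]2[C@@H]1O | intermediate
34 | lactol (C12 hemiacetal) | C=C1/C2=C/[C@H](OC(=O)[C@]3(C)CO3)/C(CO[Si](c3ccccc3)(c3ccccc3)C(C)(C)C)=C\[C@H]3O[C@@H]3[C@@]3(C)O[C@H]3[C@@H]2OC1O | intermediate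
35 | dienyl lactone (key-step precursor) | C=C1/C2=C/[C@H](OC(=O)[C@]3(C)CO3)/C(CO[Si](c3ccccc3)(c3ccccc3)C(C)(C)C)=C\[C@H]3O[C@@H]3[C@@]3(C)O[C@H]3[C@@H]2OC1=O | intermediate
36 | 8,13-endoperoxide (key-step product) | O1OCC2=C3[C@@H]1[C@H](OC(=O)[C@]1(C)CO1)/C(CO[Si](c1ccccc1)(c1ccccc1)C(C)(C)C)=C\[C@H]1O[C@@H]1[C@@]1(C)O[C@H]1[C@@H]3OC2=O | intermediate
37 | 8,13-diol | OCC1=C2[C@@H](O)[C@H](OC(=O)[C@]3(C)CO3)/C(CO[Si](c3ccccc3)(c3ccccc3)C(C)(C)C)=C\[C@H]3O[C@@H]3[C@@]3(C)O[C@H]3[C@@H]2OC1=O | intermediate
38 | 8,13-diacetate | CC(=O)OCC1=C2[C@@H](OC(C)=O)[C@H](OC(=O)[C@]3(C)CO3)/C(CO[Si](c3ccccc3)(c3ccccc3)C(C)(C)C)=C\[C@H]3O[C@@H]3[C@@]3(C)O[C@H]3[C@@H]2OC1=O | intermediate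
39 | 14-alcohol | CC(=O)OCC1=C2[C@@H](OC(C)=O)[C@H](OC(=O)[C@]3(C)CO3)/C(CO)=C\[C@H]3O[C@@H]3[C@@]3(C)O[C@H]3[C@@H]2OC1=O | intermediate
40 | 3-methylbut-2-enoic acid | CC(C)=CC(=O)O | starting material
41 | CNP0279449.1 | CC(=O)OCC1=C2[C@@H](OC(C)=O)[C@H](OC(=O)[C@]3(C)CO3)/C(COC(=O)C=C(C)C)=C\[C@H]3O[C@@H]3[C@@]3(C)O[C@H]3[C@@H]2OC1=O | target

Total step count: 30. Longest linear sequence: 25 (steps 1–11 and 17–30).

**Steps most likely to fail**

Step 26. The ester-substituted diene may react too slowly with the electrophilic oxidant. Ene oxidation at C1=C10 or bleaching of the sensitiser could then take over. The C9 ester, which sits on the open face, could also erode the facial selectivity. The fallback sets out from 35 and comes back at 38 by oxygenating the diene in two polar steps: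
- Dimethyldioxirane in acetone at −40 °C should epoxidise the more electron-rich C7=C8 bond from the same open face and give the 7,8-epoxide F1.
- Bu4NOAc/AcOH in THF then adds acetate to C13 of the α-methylene lactone, and the enolate opens the allylic C7–O bond (conjugate addition–elimination, overall SN2′). The C8–O bond is untouched, and the product is the 13-acetoxy-8-hydroxy butenolide F2.
- Acetylation as in step 28 leads to 38.

Step 21. Rotation of the enal out of its s-trans form, or a looser tether than assumed, could lead to loss of facial selectivity at C9 during ring closure. The fallback sets out from 28 and comes back at 31. The 9-epimeric alcohol F3 formed in the same Ni/Cr closure is esterified with acid 23 under Mitsunobu conditions (PPh3, diisopropyl azodicarboxylate, toluene, 0 °C) instead of by acyl transfer. C9 is then inverted while the glycidate is installed, and both epimers converge on 31.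

Step 19. The hindered allylic oxyphosphonium salt may undergo SN2′ attack at C8 or elimination instead of clean inversion. The fallback sets out from 26 and comes back at 27, and it sets C6 by reagent-controlled reduction:
- Dess–Martin oxidation of 26 gives the dienyl epoxy ketone F4.
- Corey–Bakshi–Shibata reduction with the (R)-methyl oxazaborolidine and catecholborane, with the dienyl group as the large substituent, should give the (6R)-alcohol F5.
- Acylation with pyridine-2-carboxylic acid, N,N′-dicyclohexylcarbodiimide and DMAP proceeds with retention and gives 27.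

**Further compounds**

F1 | step 26 | 7,8-epoxide of 35 (oxygen on the H6 face) | C=C1[C@]23O[C@H]2[C@H](OC(=O)[C@]2(C)CO2)/C(CO[Si](c2ccccc2)(c2ccccc2)C(C)(C)C)=C\[C@H]2O[C@@H]2[C@@]2(C)O[C@H]2[C@@H]3OC1=O
F2 | step 26 | 13-acetoxy-8-hydroxy butenolide | CC(=O)OCC1=C2[C@@H](O)[C@H](OC(=O)[C@]3(C)CO3)/C(CO[Si](c3ccccc3)(c3ccccc3)C(C)(C)C)=C\[C@H]3O[C@@H]3[C@@]3(C)O[C@H]3[C@@H]2OC1=O
F3 | step 21 | 9-epimer of macrocyclic alcohol 29 | C=C(CO[Si](C)(C)C(C)(C)C)/C1=C/[C@@H](O)/C(CO[Si](c2ccccc2)(c2ccccc2)C(C)(C)C)=C\[C@H]2O[C@@H]2[C@@]2(C)O[C@H]2[C@@H]1OC(=O)c1ccccn1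
F4 | step 19 | C6 ketone from 26 | CC(C)(C)[Si](OC/C(I)=C/[C@H]1O[C@@H]1[C@@]1(C)O[C@H]1C(=O)/C(=C\CO[Si](CC)(CC)CC)C(=C)CO[Si](C)(C)C(C)(C)C)(c1ccccc1)c1ccccc1
F5 | step 19 | (6R)-alcohol, 6-epimer of 26 | CC(C)(C)[Si](OC/C(I)=C/[C@H]1O[C@@H]1[C@@]1(C)O[C@H]1[C@H](O)/C(=C\CO[Si](CC)(CC)CC)C(=C)CO[Si](C)(C)C(C)(C)C)(c1ccccc1)c1ccccc1
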